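The vessel differs between the flasks below, while the amounts charged stay the same.

    substrate + partner ⇌ adduct (K1 = 3.3 M⁻¹, k1 = 19 M⁻¹ min⁻¹)
    adduct → target (k2 = 0.18 min⁻¹)
    partner + protic impurity → quenched reagent (k3 = 1.8 M⁻¹ min⁻¹)
    target ⇌ isomer of the product (K4 = 1.5, k4 = 0.047 min⁻¹)

| flask | substrate | partner | protic impurity | time | remark |
|---|---|---|---|---|---|
| beta | 0.20 M | 0.240 M (fed, over 4.00 min) | 0.0400 M | 8.0 min | a stirred flask in which partner is dosed at a steady rate over 4.00 min without added volume, worked up at 8.0 min |
| alpha | 0.20 M | 0.240 M | 0.0400 M | 8.0 min | a closed flask charged with all of it at once and left for 8.0 min |
| epsilon | 0.20 M | 0.240 M | 0.0400 M |  | one stirred flow tank at steady state, fed with the mixture as stated, mean residence time 8.0 min |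
| delta | 0.20 M (fed, over 4.00 min) | 0.240 M | 0.0400 M | 8.0 min | all but substrate at the start; substrate goes in evenly over 4.00 min, the run ends at 8.0 min |

- the set-up with the highest amount of target at the outlet or at the end, in percent of the substrate put in ("none" if the first two lie within 2 percentage points) (beta / alpha / epsilon / delta / none)
- amount of target at the outlet or at the end, in percent of the substrate put in, beta
- amount of target at the outlet or at the end, in percent of the substrate put in, alpha
- amount of target at the outlet or at the end, in percent of the substrate put in, epsilon
- amount of target at the outlet or at the end, in percent of the substrate put in, delta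

- the stated concentrations are those of everything mixed, before any reaction; amounts are the same in each set-up
- the feed brings no volume worth counting
- run time (beta): 8.0 min

- Adduct falls back at 5.76 min⁻¹, far faster than it goes on at 0.18 min⁻¹, so a pre-equilibrium is assumed, and the mixed charges hold 35.7% of the substrate as adduct.
- Folded together, 0.515 is the turnover number: the rate constant of the step to target, times the run time, times that bound share.
- Read as a first-order exponent for alpha, it gives a first estimate of 40.2% of the substrate turned over.
- Beta and delta are each dosed evenly, so this reckoning takes 2.00 min off their run time on average, which gives a number of 0.386 and an estimated turnover of 32.0%.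
- The stirred tank of epsilon, with turnover N/(1+N), gives an estimate of 34.0%, so this first pass puts alpha ahead of the others, with epsilon and the dosed flasks 2 percentage points apart.
- The number above counts the full charges. Going round once more, this reckoning puts alpha's mid-run pools, bound forms counted, near 0.160 M of substrate and 0.180 M of partner, less than the charges, taking 0.0200 M of partner as lost to the protic impurity besides what has gone on to target.
- Those pools give an estimate of 34.8% made, less than the first 40.2%. With target on average 4.00 min old and drifting to its isomer at 0.047 min⁻¹, this reckoning commits to 28.3% of target in alpha.
- The forecast names alpha, with 28.5% for alpha, 25% for beta, 24.2% for delta and 21.6% for epsilon, on the ground that “charging everything at once gives the highest adduct level earliest and the longest time to convert”.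
- The simulation gives alpha as best, with 28.5%, against 24.5% for beta, 23.7% for delta and 21.6% for epsilon; alpha leads beta by 4 points.
- In alpha at 0.103 min, adduct falls back 32 times faster than it goes on, and at 8.00 min target is still made 2.58 times faster than it is used up, each step taken net. Alpha's turnover number of 0.515 becomes 0.338 in a neighbouring flask with 0.14 M of partner, a ratio of 0.656. That flask ends with 18.6% of target, 0.653 of alpha's.

The numbers were set for the occasion; the rest is arithmetic.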